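Time is the one setting left to choose in this flask, and the winter run, with the same charge, follows it as far as 90.0 s.

- winter: starting material 0.12 M; protic impurity 0.024 M; the very flask that is asked about, followed so far
- flask: starting material 0.12 M; protic impurity 0.0240 M; time 20 min

winter run (percent of the starting material charged)

| time / s | intermediate / % | target / % |
|---|---|---|
| 10.0 | 0.5 | 1.4 |
| 20.0 | 3.7 | 3.3 |
| 30.0 | 3.7 | 8.9 |
| 50.0 | 6.7 | 9.6 |
| 80.0 | 7.7 | 12.5 |
| 90.0 | 6.5 | 13.8 |

(standard deviation of a reading: 1 percentage point)

- the earlier runs were read with a standard deviation of 1 percentage point

- the best time, 20 min at the latest, for intermediate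
- the amount of intermediate, in percent of the starting material charged, at that time

I add intermediate and target into one pair. The pair gains 11 points in the 20.0 s after 10.0 s, but 4 points in the 40.0 s after 50.0 s, so its rise is slowing. The last step of 0.1 points is smaller than the scatter of 1 point, so I read no stop from it.

In the last two readings intermediate makes up 35.1% of the pair; this reading is the intermediate share. If the two exchange faster than the pair changes (a quasi-equilibrium), intermediate keeps that share and peaks when the pair peaks. If the pair gains 4 points once more, by 2.17 min, I expect about 8.52% of intermediate, then or later.

The forecast gives 1.5 min and 7.5%, with “little to gain by waiting”; my time is later than its time.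

The neighbour stopped at 5.0 min has the charge of this flask, but it is read earlier than this flask held to 20 min. Each should end with its target times the share over its remainder, 0.540.

This flask peaks at 3.11 min with 8.40% of intermediate.

    starting material → intermediate (k = 0.00600 /s)
    intermediate ⇌ target (K = 1.70, k = 0.290 /s)
    intermediate ⇌ isomer of the product (K = 2.30, k = 0.0440 /s)
    starting material + protic impurity → quenched substrate (k = 0.170 /M/s)
    intermediate → decomposed reagent (k = 0.0140 /s)

At 1.69 min intermediate is still made 1.08 times as fast as it is used up, each step taken net. At the peak the flask holds 14.3% of target, and the ratio 0.540 turns that into 7.72% of intermediate, a little below the peak. The neighbour stopped at 5.0 min holds 13.3% of target, which the ratio turns into 7.18%, and it holds 7.75% of intermediate.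

All runs were generated by integration on assumed constants, and the scatter is random.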